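The bicyclo[3.2.1]octane (C1 methyl bridgehead, C2–C3–C4 acylated three-carbon bridge, C5 prenyl bridgehead, C6 CH2, C7 carbinol-bearing CH, C8 bridging carbonyl) is cut at C1–C7 and C5–C6. This returns a flat acylphloroglucinol whose C8 oxygen carries C7, C6 and the carbinol carbon as a 1,1-dimethylallyl ether. The key step exploits the fact that C1 and C5 both flank C8 in the six-membered ring: two-electron oxidation of the C2 phenol turns C1–C8–C5 into an allyl cation that takes up the tethered vinyl group, closing the C1–C7–C6–C5–C8 cyclopentane and setting C1, C5 and C7 together. The precursor is this ether with the C4 oxygen capped as a methyl ether, so that only O2 can be oxidised.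

Key step: step 7

Remarks on the chemistry (numbering as above; On is the oxygen on Cn)
- Structures: the target is (1S,5S,7S) with an (R) side chain. Its carbinol carbon on C7 lies on the C8 side of the C6–C7 bridge, which is the only arrangement a tether from O8 can deliver. Compound 11 is the key-step precursor and compound 14 the cycloadduct, each carrying the O4 methyl cap.
- Precursor design: with both flanking phenols free, either oxygen can be oxidised and only the size of methyl versus prenyl decides which of C1 and C5 receives C7. Capping O4 (next to the prenyl-bearing C5) leaves O2 as the single phenol, so C5 is para to the new carbonyl and the more electrophilic terminus. The cap also blocks oxidative chromene formation between O4 and the prenyl group and leaves no enol in the cycloadduct for the oxidant to attack. It is removed in step 8.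
- Mechanism: O8 sits on the central carbon of the C1–C8–C5 allyl unit and is twisted out of plane by its two ortho neighbours, so it does not share the charge before C–C bonding. After bonding, a planar oxocarbenium at C8 is not possible, because C8 would be a bridgehead of a 2-oxabicyclo[2.2.1]heptane. The charge is therefore expected to leave by O8–C(CH3)2 heterolysis and capture of the tertiary cation by water; the product is the same as from hydrolysis of a bridged oxonium.
- The (R) side chain makes the two faces of the oxidised ring diastereotopic, so the two facial outcomes are diastereomers and the unwanted one can be removed by chromatography if reagent control is incomplete.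
- Assumption: the (R,R) iodane (preformed from the commercial iodoarene by perborate oxidation in acetic acid) is taken to favour the face that gives 14. Its preference for attack para to the bound oxygen cannot be predicted with confidence, and the (S,S) reagent would be used if the sense proves opposite.

Step 1
Reactants: 1 2,4,6-trihydroxybenzaldehyde
Product: 2 2,6-dihydroxy-4-methoxybenzaldehyde
Conditions: Me2SO4 (1.0 equiv), K2CO3 (1.0 equiv), acetone, rt
Reagents that add atoms: dimethyl sulfate, COS(=O)(=O)OC
Why: Williamson O-methylation should occur at the 4-hydroxyl, the only one not hydrogen-bonded to the formyl group and the most acidic, when one equivalent of base and electrophile is used.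

Step 2
Reactants: 2 2,6-dihydroxy-4-methoxybenzaldehyde
Product: 3 5-methoxy-2-methylbenzene-1,3-diol
Conditions: H2 (1 atm), 10% Pd/C, AcOH, rt
Reagents that add atoms: none
Why: Catalytic hydrogenation followed by hydrogenolysis should take the formyl group through the benzylic alcohol, whose C–O bond is activated by the ortho and para oxygens, to the methyl group.

Step 3
Reactants: 3 5-methoxy-2-methylbenzene-1,3-diol, 4 (R)-2-methylbutanoic acid
Product: 6 (R)-1-(2,4-dihydroxy-6-methoxy-3-methylphenyl)-2-methylbutan-1-one, via (R)-2-methylbutanoyl chloride 5 (not isolated)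
Conditions: 4, (COCl)2, cat. DMF, CH2Cl2, 0 °C to rt; then 3, AlCl3 (3 equiv), CH2Cl2/PhNO2, 0 °C to rt
Reagents that add atoms: none
Why: Friedel–Crafts acylation with the acid chloride made in situ should go to C4 (equivalent to C6), the only free ring position of 3, and base-free chloride formation plus acylation at or below room temperature should preserve the (R) centre and the methyl ether, whose neighbouring carbonyl is held in the aluminium chelate with the 2-phenoxide.

Step 4
Reactants: 6 (R)-1-(2,4-dihydroxy-6-methoxy-3-methylphenyl)-2-methylbutan-1-one, 7 prenyl bromide (1-bromo-3-methylbut-2-ene)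
Product: 8 (R)-1-[2,4-dihydroxy-6-methoxy-3-methyl-5-(3-methylbut-2-en-1-yl)phenyl]-2-methylbutan-1-one
Conditions: KOH (1.1 equiv), H2O, 0 °C to rt
Reagents that add atoms: none
Why: Phenoxide C-alkylation in water, where hydrogen bonding shields the oxygen of the unchelated 4-phenoxide, should place the prenyl group on the only unsubstituted ring carbon ortho to it.

Step 5
Reactants: 8 (R)-1-[2,4-dihydroxy-6-methoxy-3-methyl-5-(3-methylbut-2-en-1-yl)phenyl]-2-methylbutan-1-one, 9 3-chloro-3-methylbut-1-yne
Product: 10 (R)-1-[2-hydroxy-6-methoxy-3-methyl-4-(2-methylbut-3-yn-2-yloxy)-5-(3-methylbut-2-en-1-yl)phenyl]-2-methylbutan-1-one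
Conditions: CuCl2·2H2O (1 mol %), DBU, MeCN, 0 °C
Reagents that add atoms: none
Why: Copper-catalysed propargylic O-alkylation of a phenol by a tertiary propargyl chloride (through a copper allenylidene) should form the tertiary ether at the 4-hydroxyl, because the 2-hydroxyl is locked in a hydrogen bond to the ketone.

Step 6
Reactants: 10 (R)-1-[2-hydroxy-6-methoxy-3-methyl-4-(2-methylbut-3-yn-2-yloxy)-5-(3-methylbut-2-en-1-yl)phenyl]-2-methylbutan-1-one
Product: 11 (R)-1-[2-hydroxy-6-methoxy-3-methyl-4-(2-methylbut-3-en-2-yloxy)-5-(3-methylbut-2-en-1-yl)phenyl]-2-methylbutan-1-one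
Conditions: H2 (1 atm), Pd/CaCO3 poisoned with Pb(OAc)2, quinoline, EtOAc, 0 °C to rt
Reagents that add atoms: none
Why: Alkyne semihydrogenation over lead-poisoned palladium should stop at the vinyl group and leave the trisubstituted prenyl alkene and the aryl ketone untouched, and the product is kept cold so that the aryl 1,1-dimethylallyl ether does not undergo Claisen rearrangement.

Step 7
Reactants: 11 (R)-1-[2-hydroxy-6-methoxy-3-methyl-4-(2-methylbut-3-en-2-yloxy)-5-(3-methylbut-2-en-1-yl)phenyl]-2-methylbutan-1-one
Product: 14 (1R,5R,7S)-7-(2-hydroxypropan-2-yl)-4-methoxy-1-methyl-3-[(2R)-2-methylbutanoyl]-5-(3-methylbut-2-en-1-yl)bicyclo[3.2.1]oct-3-ene-2,8-dione, via cyclohexadienone cation 12 (not isolated), via tertiary carbocation 13 (not isolated)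
Conditions: ArI(OAc)2 (Ar = 2,6-bis[(R)-1-(mesitylcarbamoyl)ethoxy]phenyl, 1.1 equiv), HFIP/CH2Cl2 (1:4), −40 °C; then H2O, THF, −40 °C to rt
Reagents that add atoms: water, O
Why: Proposed new method: ligand exchange puts the trivalent-iodine reagent on O2, and loss of the iodoarene leaves cation 12, in which C2 is a carbonyl, C5 (para to it) carries most of the charge and O8 is a spectator on the central carbon of the C1–C8–C5 allyl unit. The terminal vinyl carbon C6 should bond first to C5 (Markovnikov, six-membered transition state through O8) and the developing secondary cation at C7 is then taken by C1, the enol-ether carbon of C1=C8–O, so the C1–C7–C6–C5–C8 cyclopentane closes in cycloaddition mode as an asynchronous (3+2) annulation of the allyl cation onto the alkene, which is a (5+2) cycloaddition when counted over C1–C2–C3–C4–C5. Because C8 cannot become a planar oxocarbenium inside the 2-oxabicyclo[2.2.1]heptane that this creates, the charge is expected to leave by heterolysis of the O8–C(CH3)2 bond, giving the C8 ketone and tertiary cation 13, which water quenches to the carbinol. The closest known reactions are the cationic (5+2) cycloadditions of oxidised 4-alkoxyphenols and of quinone monoketals with alkenes, where the alkene spans the two carbons ortho to the oxidised oxygen and any tether is carbon-based, whereas here the oxidised oxygen is meta to the bridging carbon and the tether runs through the bridging oxygen. C7 is set relative to C1 and C5 by the two-atom tether, which can only deliver the carbinol carbon syn to C8, and the absolute sense at C1 and C5 should come from the chiral iodane on O2, which screens one face while the vinyl group adds to the other. The step needs C6 to bond to C5 and C7 to C1, which the methyl cap on O4 secures by making C5 the para and most electrophilic terminus, reinforced by methyl at C1 being smaller than prenyl at C5 against the gem-dimethyl group.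

Step 8
Reactants: 14 (1R,5R,7S)-7-(2-hydroxypropan-2-yl)-4-methoxy-1-methyl-3-[(2R)-2-methylbutanoyl]-5-(3-methylbut-2-en-1-yl)bicyclo[3.2.1]oct-3-ene-2,8-dione
Product: 15 (1S,5S,7S)-2-hydroxy-7-(2-hydroxypropan-2-yl)-1-methyl-3-[(2R)-2-methylbutanoyl]-5-(3-methylbut-2-en-1-yl)bicyclo[3.2.1]oct-2-ene-4,8-dione (CNP0201042.1)
Conditions: LiCl, DMSO, 120 °C; then 1 M HCl
Reagents that add atoms: none
Why: Nucleophilic O-demethylation (SN2 attack of chloride on the methyl group) of a vinylogous methyl ester whose leaving group is a β-triketonate is the usual last step for bridged acylphloroglucinols, and its neutral conditions should spare the prenyl group, the tertiary alcohol and the (R) centre.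

Compound list
1 | 2,4,6-trihydroxybenzaldehyde | O=Cc1c(O)cc(O)cc1O | starting material
2 | 2,6-dihydroxy-4-methoxybenzaldehyde | COc1cc(O)c(C=O)c(O)c1 | intermediate
3 | 5-methoxy-2-methylbenzene-1,3-diol | COc1cc(O)c(C)c(O)c1 | intermediate
4 | (R)-2-methylbutanoic acid | CC[C@@H](C)C(O)=O | starting material
5 | (R)-2-methylbutanoyl chloride | CC[C@@H](C)C(Cl)=O | intermediate (not isolated)
6 | (R)-1-(2,4-dihydroxy-6-methoxy-3-methylphenyl)-2-methylbutan-1-one | CC[C@@H](C)C(=O)c1c(O)c(C)c(O)cc1OC | intermediate
7 | prenyl bromide (1-bromo-3-methylbut-2-ene) | CC(C)=CCBr | starting material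
8 | (R)-1-[2,4-dihydroxy-6-methoxy-3-methyl-5-(3-methylbut-2-en-1-yl)phenyl]-2-methylbutan-1-one | CC[C@@H](C)C(=O)c1c(O)c(C)c(O)c(CC=C(C)C)c1OC | intermediate
9 | 3-chloro-3-methylbut-1-yne | CC(C)(Cl)C#C | starting material
10 | (R)-1-[2-hydroxy-6-methoxy-3-methyl-4-(2-methylbut-3-yn-2-yloxy)-5-(3-methylbut-2-en-1-yl)phenyl]-2-methylbutan-1-one | CC[C@@H](C)C(=O)c1c(O)c(C)c(OC(C)(C)C#C)c(CC=C(C)C)c1OC | intermediate
11 | (R)-1-[2-hydroxy-6-methoxy-3-methyl-4-(2-methylbut-3-en-2-yloxy)-5-(3-methylbut-2-en-1-yl)phenyl]-2-methylbutan-1-one (key-step precursor) | CC[C@@H](C)C(=O)c1c(O)c(C)c(OC(C)(C)C=C)c(CC=C(C)C)c1OC | intermediate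
12 | cyclohexadienone cation from 11 (C2 carbonyl, charge drawn at C5) | CC[C@@H](C)C(=O)C1=C(OC)[C+](CC=C(C)C)C(OC(C)(C)C=C)=C(C)C1=O | intermediate (not isolated)
13 | tertiary carbocation of the cycloadduct (C8 ketone, cationic carbon on C7) | CC[C@@H](C)C(=O)C1=C(OC)[C@@]2(CC=C(C)C)C[C@H]([C+](C)C)[C@](C)(C2=O)C1=O | intermediate (not isolated)
14 | (1R,5R,7S)-7-(2-hydroxypropan-2-yl)-4-methoxy-1-methyl-3-[(2R)-2-methylbutanoyl]-5-(3-methylbut-2-en-1-yl)bicyclo[3.2.1]oct-3-ene-2,8-dione (key-step product) | CC[C@@H](C)C(=O)C1=C(OC)[C@@]2(CC=C(C)C)C[C@H](C(C)(C)O)[C@](C)(C2=O)C1=O | intermediate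
15 | (1S,5S,7S)-2-hydroxy-7-(2-hydroxypropan-2-yl)-1-methyl-3-[(2R)-2-methylbutanoyl]-5-(3-methylbut-2-en-1-yl)bicyclo[3.2.1]oct-2-ene-4,8-dione | CC[C@@H](C)C(=O)C1=C(O)[C@@]2(C)C(=O)[C@](CC=C(C)C)(C[C@@H]2C(C)(C)O)C1=O | target

Total steps: 8. Longest linear sequence: 8 (1 to 15); 4, 7 and 9 enter as single building blocks.

Steps most likely to fail

1. Step 7 (Proposed new method).
- What may go wrong: acetate or water may capture the oxidised ring at C1 or C5, or a benzylic proton may be lost to a quinone methide, faster than the unactivated vinyl group adds. The tertiary allyl ether may ionise. The secondary cation at C7 may rearrange or eliminate before the second bond forms. Facial selectivity may be poor, or C6 may bond to C1.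
- Fallback (known chemistry, from 8, back at 14): dearomative C-alkylation of 8 with a second equivalent of 7 (aq. KOH, 0 °C) should give the 6,6-diprenyl dienone F1. PhI(OAc)2 and TEMPO in THF at −78 °C to rt should then oxidise its C2 enol to the C1 radical, which closes 5-exo onto one prenyl group on C5 (forming C1–C7) and is trapped at the tertiary carbon to give the O-(2,2,6,6-tetramethylpiperidin-1-yl) ether of 14 F2. Zn in AcOH cleaves the N–O bond to 14. This sequence gives up control over which prenyl group reacts and over C7, so 14 would have to be separated from its diastereomers.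

2. Step 5.
- What may go wrong: etherification of a phenol flanked by methyl and prenyl with a tertiary electrophile may stall or divert to dearomative C-alkylation.
- Fallback (from 8, back at 11, bypassing 10 and step 6): 2-methylbut-3-en-2-ol and Boc2O (DMAP) give tert-butyl 2-methylbut-3-en-2-yl carbonate F3. With 8 and Pd(PPh3)4 (zerovalent palladium) in THF at 0 °C, decarboxylative O-allylation at the more substituted allyl terminus should deliver the 1,1-dimethylallyl ether 11 directly.

3. Step 4.
- What may go wrong: O-prenylation and dearomative alkylation at the methyl-bearing carbon may compete with C-alkylation at C5.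
- Fallback (from 6, back at 8): 6 is O-alkylated with 9 under the conditions of step 5 to the propargyl ether F4 and semihydrogenated as in step 6 to the 1,1-dimethylallyl ether F5. Heating (toluene or PhNEt2, about 110 °C) should then bring about the aromatic Claisen rearrangement, which delivers the allyl unit, inverted to prenyl, to the only free ortho carbon and gives 8.

Further compounds
F1 | step 7 | 3-hydroxy-5-methoxy-2-methyl-4-[(2R)-2-methylbutanoyl]-6,6-bis(3-methylbut-2-en-1-yl)cyclohexa-2,4-dien-1-one | CC[C@@H](C)C(=O)C1=C(OC)C(CC=C(C)C)(CC=C(C)C)C(=O)C(C)=C1O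
F2 | step 7 | (1R,5R,7S)-4-methoxy-1-methyl-3-[(2R)-2-methylbutanoyl]-5-(3-methylbut-2-en-1-yl)-7-{2-[(2,2,6,6-tetramethylpiperidin-1-yl)oxy]propan-2-yl}bicyclo[3.2.1]oct-3-ene-2,8-dione | CC[C@@H](C)C(=O)C1=C(OC)[C@@]2(CC=C(C)C)C[C@H](C(C)(C)ON3C(C)(C)CCCC3(C)C)[C@](C)(C2=O)C1=O
F3 | step 5 | tert-butyl 2-methylbut-3-en-2-yl carbonate | CC(C)(C)OC(=O)OC(C)(C)C=C
F4 | step 4 | (R)-1-[2-hydroxy-6-methoxy-3-methyl-4-(2-methylbut-3-yn-2-yloxy)phenyl]-2-methylbutan-1-one | CC[C@@H](C)C(=O)c1c(O)c(C)c(OC(C)(C)C#C)cc1OC
F5 | step 4 | (R)-1-[2-hydroxy-6-methoxy-3-methyl-4-(2-methylbut-3-en-2-yloxy)phenyl]-2-methylbutan-1-one | CC[C@@H](C)C(=O)c1c(O)c(C)c(OC(C)(C)C=C)cc1OC
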